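The route rests on the 1,5-relationship between the C4 ketone of the chroman-2,4-dione ring and the side-chain carbonyl, joined through quaternary C3 and two CH2 groups. It also uses aryl oxygen O1 of the C2 lactone as a tether. Cutting C3–C4 and the CH2–CH2 bond gives a salicylic acid-derived aryl β-keto thioester whose phenol oxygen carries a 2-farnesylacrylate. One photochemical operation, intramolecular enol–alkene [2+2] cycloaddition followed by retro-aldol opening of the cyclobutanol, closes the lactone ring, sets C3 from a prochiral sp2 carbon and frees a thioester arm. This arm is then coupled with a separately made silylated (S,Z)-diynol, and desilylation ends the route.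

Key step: step 7

Shorthand: farnesyl stands for (2E,6E)-3,7,11-trimethyldodeca-2,6,10-trien-1-yl.
Assumption: the ligand antipodes written in steps 7 and 11 are those expected to lead to 3S and to the S-carbinol; both antipodes of each ligand are commercial, so an opposite sense of induction would be met by exchanging the ligand alone.

Step 1
Reactants: 1 triethyl phosphonoacetate; 2 (2E,6E)-farnesyl bromide
Product: 3 triethyl 2-[(2E,6E)-farnesyl]phosphonoacetate (racemic at the α-carbon)
Conditions: NaH, THF, 0 °C; then 2, 0 °C → rt (slight excess of 1)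
Reagents that add atoms: none
Why: Alkylation of the sodium phosphonoacetate carbanion by a primary allylic bromide is a plain SN2 reaction that leaves both E-alkenes untouched, and the slight excess of 1 holds back double alkylation.

Step 2
Reactants: 3 triethyl 2-[(2E,6E)-farnesyl]phosphonoacetate
Product: 4 ethyl 2-[(2E,6E)-farnesyl]acrylate
Conditions: 37 % aq. HCHO, K2CO3, THF/H2O, 70 °C
Reagents that add atoms: formaldehyde, C=O
Why: Horner–Wadsworth–Emmons methylenation of an α-substituted phosphonoacetate with aqueous formaldehyde and carbonate is the standard entry to 2-alkylacrylates and is too mild to move the skipped diene into conjugation.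

Step 3
Reactants: 4 ethyl 2-[(2E,6E)-farnesyl]acrylate
Product: 5 2-[(2E,6E)-farnesyl]acrylic acid
Conditions: LiOH, THF/H2O, rt; then cold 1 M HCl to pH 3
Reagents that add atoms: lithium hydroxide, [Li+].[OH-]
Why: Ester saponification in a methanol-free medium avoids alkoxide conjugate addition, and the brief cold acidification does not protonate the trisubstituted alkenes.

Step 4
Reactants: 5 2-[(2E,6E)-farnesyl]acrylic acid; 6 salicylic acid
Product: 8 2-({2-[(2E,6E)-farnesyl]acryloyl}oxy)benzoic acid, via 2-farnesylacryloyl chloride 7 (not isolated)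
Conditions: 1-chloro-N,N,2-trimethylprop-1-en-1-amine, CH2Cl2, 0 °C; then 6, pyridine, BHT (trace), 0 °C → rt; dilute HCl wash
Reagents that add atoms: none
Why: Neutral acid chloride formation with an α-chloroenamine spares the acid-sensitive triene, and pyridine-mediated O-acylation of salicylic acid (the reaction type that gives aspirin homologues) mounts the acrylate on O1 before any β-keto thioester exists, because a free ortho-hydroxyaryl β-keto thioester would lactonise to 4-hydroxycoumarin with loss of ethanethiol.

Step 5
Reactants: 9 Meldrum's acid; 10 ethanethiol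
Product: 11 3-(ethylsulfanyl)-3-oxopropanoic acid (malonic acid half thioester)
Conditions: toluene, sealed tube, 90 °C
Reagents that add atoms: none
Why: Thermal ring opening of Meldrum's acid by a thiol with loss of acetone is the usual preparation of malonic acid half thioesters, and doing it on this small fragment keeps free thiol away from the acrylate and the farnesyl alkenes.

Step 6
Reactants: 8 2-({2-[(2E,6E)-farnesyl]acryloyl}oxy)benzoic acid; 11 3-(ethylsulfanyl)-3-oxopropanoic acid
Product: 14 2-[3-(ethylsulfanyl)-3-oxopropanoyl]phenyl 2-[(2E,6E)-farnesyl]acrylate, via acyl imidazolide 12 (not isolated), via magnesium half-thiomalonate 13 (not isolated)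
Conditions: a) 8, CDI (1.0 equiv), THF, 0 °C → rt; b) 11, Mg(OEt)2, THF, rt, then evaporation; c) a + b, THF, rt; cold 0.5 M HCl
Reagents that add atoms: none
Why: Decarboxylative Claisen condensation of a magnesium malonate half thioester with an acyl imidazolide (Masamune–Brooks C-acylation) runs at room temperature without added base, so the aryl acrylate should survive and the product stays an unreactive magnesium chelate until the acidic quench, which guards against O-to-C acyl migration of the Baker–Venkataraman type.

Step 7
Reactants: 14 2-[3-(ethylsulfanyl)-3-oxopropanoyl]phenyl 2-[(2E,6E)-farnesyl]acrylate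
Product: 16 S-ethyl 3-{(3S)-3-[(2E,6E)-farnesyl]-2,4-dioxochroman-3-yl}propanethioate, via cyclobutanol 15 (not isolated)
Conditions: [Ru(bpy)3](PF6)2 (2.5 mol %), Sc(OTf)3 (10 mol %), (S,S)-tBu-PyBox (15 mol %), 4 Å MS, iPrOAc/MeCN (3:1), 0.01 M, freeze–pump–thaw, blue LEDs (455 nm), 0 °C
Reagents that add atoms: none
Why: Proposed new method: scandium–PyBox chelates the two carbonyl oxygens of the strongly enolised β-keto thioester, and only this chelated aryl enol should have a triplet low enough for energy transfer from excited [Ru(bpy)3]2+, so that the enol carbon (future C4) bonds to the acrylate α-carbon (future C3), the thioester α-carbon bonds to the acrylate CH2, and the triplet 1,4-diradical closes after spin inversion to cyclobutanol 15. The lactone ring O1–C2–C3–C4–C4a–C8a closes in a 6-exo-trig mode across the four-atom aryl ester tether and the transient four-membered ring by diradical recombination, whereas the crossed mode (7-endo, then a benzo-fused bicyclo[4.1.1] lactone) is so strained that its diradical should fall back to 14, and the nearest farnesyl alkene is out of reach of any small-ring closure. In 15 the scandium-bound C4 oxygen pushes and two ring bonds could break, but cleavage of C4–CH(COSEt) gives the better stabilised, less substituted thioester enolate and keeps the six-membered lactone, while cleavage of C4–C3 would give a tertiary ester enolate in an eight-membered ring; protonation then leaves the C4 ketone and the CH2CH2C(O)SEt arm. C3 is the only stereocentre that survives: the ligand shields one face of the flat chelated enol and thus fixes C4, and the obligatory cis fusion of the 6/4 ring pair passes that choice on to the acrylate face, so C3 is controlled although the Lewis acid is not bound to the acrylate. The closest known reaction types are the visible-light-sensitised De Mayo reaction of enolised 1,3-dicarbonyl compounds with alkenes and the chiral Lewis acid-catalysed triplet [2+2] photocycloaddition of chelating aryl enones. Racemic background is held down because unbound 14 is not sensitised, and high dilution together with exclusion of oxygen, base and water guards against intermolecular Michael addition, singlet-oxygen ene reaction of the farnesyl chain, O-to-C acyl migration and release of triflic acid.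

Step 8
Reactants: 17 dec-2-yn-1-ol
Product: 18 (Z)-dec-2-en-1-ol
Conditions: H2 (1 atm), Pd/CaCO3 poisoned with Pb(OAc)2 (Lindlar catalyst), quinoline, hexane, rt
Reagents that add atoms: none
Why: Lindlar semihydrogenation delivers both hydrogens to the same face of the alkyne and so gives the Z-allylic alcohol, with quinoline holding back over-reduction.

Step 9
Reactants: 18 (Z)-dec-2-en-1-ol
Product: 19 (Z)-dec-2-enal
Conditions: activated MnO2, CH2Cl2, 0 °C → rt, dark; filtration through Celite, used crude
Reagents that add atoms: none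
Why: Heterogeneous allylic oxidation with activated MnO2 is neutral and needs only filtration, so the Z-enal is never exposed to acid, base or silica gel that would isomerise it.

Step 10
Reactants: 20 1,4-bis(trimethylsilyl)buta-1,3-diyne
Product: 22 buta-1,3-diynyl(trimethyl)silane, via lithium diynide 21 (not isolated)
Conditions: MeLi·LiBr (1.0 equiv), Et2O, 0 °C → rt; then H2O, 0 °C; kept as a dried toluene solution
Reagents that add atoms: none
Why: Methyllithium attacks one silicon of the symmetric bis-silyl diyne and expels the stabilised diynyl anion, whose charge protects the second silyl group, so protonation gives the mono-silylated terminal diyne.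

Step 11
Reactants: 19 (Z)-dec-2-enal; 22 buta-1,3-diynyl(trimethyl)silane
Product: 24 (5S,6Z)-1-(trimethylsilyl)tetradec-6-ene-1,3-diyn-5-ol, via methylzinc diynide 23 (not isolated)
Conditions: (R,R)-ProPhenol (20 mol %), Ph3P=O (40 mol %), Me2Zn, toluene, 0–4 °C; then 19; aqueous quench
Reagents that add atoms: none
Why: Catalytic asymmetric alkynylation with a dinuclear zinc–ProPhenol complex is established for terminal 1,3-diynes and α,β-unsaturated aldehydes, the chiral pocket should guide the zinc diynide to the Re face of the aldehyde and so set 5S, and the cold, non-basic medium should leave the Z-alkene in place.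

Step 12
Reactants: 24 (5S,6Z)-1-(trimethylsilyl)tetradec-6-ene-1,3-diyn-5-ol
Product: 25 tert-butyl(dimethyl){[(5S,6Z)-1-(trimethylsilyl)tetradec-6-ene-1,3-diyn-5-yl]oxy}silane
Conditions: TBSCl, imidazole, CH2Cl2, 0 °C → rt
Reagents that add atoms: tert-butyldimethylsilyl chloride (TBSCl), CC(C)(C)[Si](C)(C)Cl
Why: Imidazole-promoted silylation of a secondary alcohol does not touch the stereocentre, and the TBS ether is chosen because it outlasts the next two steps yet leaves under mild fluoride conditions.

Step 13
Reactants: 25 tert-butyl(dimethyl){[(5S,6Z)-1-(trimethylsilyl)tetradec-6-ene-1,3-diyn-5-yl]oxy}silane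
Product: 26 tert-butyl(dimethyl)[(5S,6Z)-tetradec-6-ene-1,3-diyn-5-yloxy]silane
Conditions: K2CO3 (cat.), MeOH/THF, 0 °C, short contact; used at once
Reagents that add atoms: none
Why: Carbonate-catalysed methanolysis cleaves the C(sp)–Si bond of a diynylsilane far faster than the hindered O–Si bond, which is the usual way to unmask a terminal diyne.

Step 14
Reactants: 16 S-ethyl 3-{(3S)-3-[(2E,6E)-farnesyl]-2,4-dioxochroman-3-yl}propanethioate; 26 tert-butyl(dimethyl)[(5S,6Z)-tetradec-6-ene-1,3-diyn-5-yloxy]silane
Product: 27 (3S)-3-[(8S,9Z)-8-(tert-butyldimethylsilyloxy)-3-oxoheptadec-9-ene-4,6-diyn-1-yl]-3-[(2E,6E)-farnesyl]chroman-2,4-dione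
Conditions: PdCl2(dppf) (10 mol %), P(2-furyl)3 (25 mol %), CuI (1.7 equiv), Et3N, DMF, argon, 40–50 °C
Reagents that add atoms: none
Why: This is the known thiol ester variant of the acyl Sonogashira coupling, in which zerovalent palladium inserts into the C(O)–S bond, the copper acetylide transfers the diynyl group and excess CuI binds the ethanethiolate so that it cannot add to the new ynone, while quaternary C3 has no acidic hydrogen and cannot epimerise by enolisation.

Step 15
Reactants: 27 (3S)-3-[(8S,9Z)-8-(tert-butyldimethylsilyloxy)-3-oxoheptadec-9-ene-4,6-diyn-1-yl]-3-[(2E,6E)-farnesyl]chroman-2,4-dione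
Product: 28 (3S)-3-[(8S,9Z)-8-hydroxy-3-oxoheptadec-9-ene-4,6-diyn-1-yl]-3-[(2E,6E)-farnesyl]chroman-2,4-dione (CNP0346147.1)
Conditions: HF·pyridine, THF, polypropylene vessel, 0 °C; pH 7 phosphate buffer
Reagents that add atoms: none
Why: Fluoride cleavage of the silyl ether in a weakly acidic, anhydrous medium breaks only the O–Si bond, so the base-sensitive diynone, the activated aryl lactone and both stereocentres stay untouched.

Compound list
1 | triethyl phosphonoacetate | CCOC(=O)CP(=O)(OCC)OCC | starting material
2 | (2E,6E)-farnesyl bromide | BrC/C=C(\C)CC/C=C(\C)CCC=C(C)C | starting material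
3 | triethyl 2-[(2E,6E)-farnesyl]phosphonoacetate, racemic | CCOC(=O)C(C/C=C(\C)CC/C=C(\C)CCC=C(C)C)P(=O)(OCC)OCC | intermediate
4 | ethyl 2-[(2E,6E)-farnesyl]acrylate = ethyl (4E,8E)-5,9,13-trimethyl-2-methylidenetetradeca-4,8,12-trienoate | CCOC(=O)C(=C)C/C=C(\C)CC/C=C(\C)CCC=C(C)C | intermediate
5 | 2-[(2E,6E)-farnesyl]acrylic acid | OC(=O)C(=C)C/C=C(\C)CC/C=C(\C)CCC=C(C)C | intermediate
6 | salicylic acid | OC(=O)c1ccccc1O | starting material
7 | 2-[(2E,6E)-farnesyl]acryloyl chloride | ClC(=O)C(=C)C/C=C(\C)CC/C=C(\C)CCC=C(C)C | intermediate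
8 | 2-({2-[(2E,6E)-farnesyl]acryloyl}oxy)benzoic acid | OC(=O)c1ccccc1OC(=O)C(=C)C/C=C(\C)CC/C=C(\C)CCC=C(C)C | intermediate
9 | Meldrum's acid (2,2-dimethyl-1,3-dioxane-4,6-dione) | CC1(C)OC(=O)CC(=O)O1 | starting material
10 | ethanethiol | CCS | starting material
11 | 3-(ethylsulfanyl)-3-oxopropanoic acid | CCSC(=O)CC(=O)O | intermediate
12 | 2-(1H-imidazole-1-carbonyl)phenyl 2-[(2E,6E)-farnesyl]acrylate | O=C(c1ccccc1OC(=O)C(=C)C/C=C(\C)CC/C=C(\C)CCC=C(C)C)n1ccnc1 | intermediate
13 | magnesium bis[3-(ethylsulfanyl)-3-oxopropanoate] | CCSC(=O)CC(=O)[O-].CCSC(=O)CC(=O)[O-].[Mg+2] | intermediate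
14 | 2-[3-(ethylsulfanyl)-3-oxopropanoyl]phenyl 2-[(2E,6E)-farnesyl]acrylate | CCSC(=O)CC(=O)c1ccccc1OC(=O)C(=C)C/C=C(\C)CC/C=C(\C)CCC=C(C)C | intermediate
15 | S-ethyl (2aR,8bS)-2a-[(2E,6E)-farnesyl]-8b-hydroxy-3-oxo-1,2,2a,8b-tetrahydro-3H-cyclobuta[c]chromene-1-carbothioate, cis-fused, C1 undefined and lost on opening | CCSC(=O)C1C[C@@]2(C/C=C(\C)CC/C=C(\C)CCC=C(C)C)C(=O)Oc3ccccc3[C@@]12O | intermediate
16 | S-ethyl 3-{(3S)-3-[(2E,6E)-farnesyl]-2,4-dioxochroman-3-yl}propanethioate | CCSC(=O)CC[C@@]1(C/C=C(\C)CC/C=C(\C)CCC=C(C)C)C(=O)Oc2ccccc2C1=O | intermediate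
17 | dec-2-yn-1-ol | CCCCCCCC#CCO | starting material
18 | (Z)-dec-2-en-1-ol | CCCCCCC/C=C\CO | intermediate
19 | (Z)-dec-2-enal | CCCCCCC/C=C\C=O | intermediate
20 | 1,4-bis(trimethylsilyl)buta-1,3-diyne | C[Si](C)(C)C#CC#C[Si](C)(C)C | starting material
21 | lithium 4-(trimethylsilyl)buta-1,3-diyn-1-ide | [Li]C#CC#C[Si](C)(C)C | intermediate
22 | buta-1,3-diynyl(trimethyl)silane | C#CC#C[Si](C)(C)C | intermediate
23 | methyl[4-(trimethylsilyl)buta-1,3-diyn-1-yl]zinc | C[Zn]C#CC#C[Si](C)(C)C | intermediate
24 | (5S,6Z)-1-(trimethylsilyl)tetradec-6-ene-1,3-diyn-5-ol | CCCCCCC/C=C\[C@H](O)C#CC#C[Si](C)(C)C | intermediate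
25 | tert-butyl(dimethyl){[(5S,6Z)-1-(trimethylsilyl)tetradec-6-ene-1,3-diyn-5-yl]oxy}silane | CCCCCCC/C=C\[C@H](O[Si](C)(C)C(C)(C)C)C#CC#C[Si](C)(C)C | intermediate
26 | tert-butyl(dimethyl)[(5S,6Z)-tetradec-6-ene-1,3-diyn-5-yloxy]silane | CCCCCCC/C=C\[C@H](O[Si](C)(C)C(C)(C)C)C#CC#C | intermediate
27 | (3S)-3-[(8S,9Z)-8-(tert-butyldimethylsilyloxy)-3-oxoheptadec-9-ene-4,6-diyn-1-yl]-3-[(2E,6E)-farnesyl]chroman-2,4-dione | CCCCCCC/C=C\[C@H](O[Si](C)(C)C(C)(C)C)C#CC#CC(=O)CC[C@@]1(C/C=C(\C)CC/C=C(\C)CCC=C(C)C)C(=O)Oc2ccccc2C1=O | intermediate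
28 | (3S)-3-[(8S,9Z)-8-hydroxy-3-oxoheptadec-9-ene-4,6-diyn-1-yl]-3-[(2E,6E)-farnesyl]chroman-2,4-dione | CCCCCCC/C=C\[C@H](O)C#CC#CC(=O)CC[C@@]1(C/C=C(\C)CC/C=C(\C)CCC=C(C)C)C(=O)Oc2ccccc2C1=O | target

Total step count: 15
Longest linear sequence: 8 steps (1, 2, 3, 4, 6, 7, 14, 15)

Steps most likely to fail

**Step 7.**
- Energy transfer to the chelated enol may be too slow.
- The excited state may decay unproductively, because the aryl ester seldom adopts the s-cis rotamer that brings C3 next to C4.
- The relay of ligand chirality to the acrylate face may be weak.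
- The retro-aldol may open the wrong ring bond.
- The Lewis acid may trigger O-to-C acyl migration or acid-induced cyclisation of the farnesyl chain.

The fallback sets out from 2 and 10 and comes back at 16.
- Commercial 4-hydroxycoumarin is C3-alkylated with 2 (K2CO3, aqueous acetone, removal of the O-alkyl isomer by chromatography) to 4-hydroxy-3-[(2E,6E)-farnesyl]coumarin F1.
- Acryloyl chloride and 10 (Et3N, BHT, CH2Cl2, −78 °C) give S-ethyl prop-2-enethioate F2.
- An enantioselective Michael addition of F1 to F2 under a bifunctional cinchona alkaloid thiourea catalyst (toluene, −20 °C) gives 16. This is a known way from cyclic α-substituted β-dicarbonyl compounds and acrylic thioesters to all-carbon quaternary centres, and the pseudoenantiomeric catalyst is chosen for 3S.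

**Step 14.**
- The amine may induce retro-Michael loss of the C3 arm.
- The configuration of the doubly activated carbinol carbon may erode once the ynone has formed.
- The terminal diyne may homocouple oxidatively.
- Thiolate may add to the ynone.

The fallback sets out from 16 and 26 and comes back at 27.
- Fukuyama reduction of 16 (Et3SiH, Pd/C, acetone, rt) gives 3-{(3S)-3-[(2E,6E)-farnesyl]-2,4-dioxochroman-3-yl}propanal F3.
- 26 is deprotonated (n-BuLi, THF, −78 °C) to lithium (5S,6Z)-5-(tert-butyldimethylsilyloxy)tetradec-6-ene-1,3-diyn-1-ide F4.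
- F4 adds to the aldehyde at −78 °C and is quenched cold with acetic acid, so that the alkoxide cannot attack the lactone. This gives the propargylic alcohol (epimers at the new carbinol) F5.
- Immediate Dess–Martin oxidation (NaHCO3, CH2Cl2, 0 °C) gives 27.

**Step 11.**
- The enal may isomerise from Z to E before addition.
- Facial selectivity may be modest, because the Z-substituent sits close to the carbonyl group.

The fallback sets out from 19 and 21 and comes back at 24.
- The lithium diynide 21, taken from step 10 before the quench, is added to 19 (THF, −78 °C) to give racemic (Z)-1-(trimethylsilyl)tetradec-6-ene-1,3-diyn-5-ol F6.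
- MnO2 oxidation gives (Z)-1-(trimethylsilyl)tetradec-6-ene-1,3-diyn-5-one F7.
- Midland reduction with (S)-Alpine-Borane (B-isopinocampheyl-9-borabicyclo[3.3.1]nonane from (−)-α-pinene, neat, rt), in which the slim diynyl group acts as the small substituent, gives 24.

Further compounds
F1 | step 7 | 4-hydroxy-3-[(2E,6E)-farnesyl]coumarin | O=C1Oc2ccccc2C(O)=C1C/C=C(\C)CC/C=C(\C)CCC=C(C)C
F2 | step 7 | S-ethyl prop-2-enethioate | C=CC(=O)SCC
F3 | step 14 | 3-{(3S)-3-[(2E,6E)-farnesyl]-2,4-dioxochroman-3-yl}propanal | O=CCC[C@@]1(C/C=C(\C)CC/C=C(\C)CCC=C(C)C)C(=O)Oc2ccccc2C1=O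
F4 | step 14 | lithium (5S,6Z)-5-(tert-butyldimethylsilyloxy)tetradec-6-ene-1,3-diyn-1-ide | CCCCCCC/C=C\[C@H](O[Si](C)(C)C(C)(C)C)C#CC#C[Li]
F5 | step 14 | (3S)-3-[(8S,9Z)-8-(tert-butyldimethylsilyloxy)-3-hydroxyheptadec-9-ene-4,6-diyn-1-yl]-3-[(2E,6E)-farnesyl]chroman-2,4-dione, epimers at the new carbinol | CCCCCCC/C=C\[C@H](O[Si](C)(C)C(C)(C)C)C#CC#CC(O)CC[C@@]1(C/C=C(\C)CC/C=C(\C)CCC=C(C)C)C(=O)Oc2ccccc2C1=O
F6 | step 11 | racemic (Z)-1-(trimethylsilyl)tetradec-6-ene-1,3-diyn-5-ol | CCCCCCC/C=C\C(O)C#CC#C[Si](C)(C)C
F7 | step 11 | (Z)-1-(trimethylsilyl)tetradec-6-ene-1,3-diyn-5-one | CCCCCCC/C=C\C(=O)C#CC#C[Si](C)(C)C
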